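Retrosynthesis: the O7–S bond and the four O–benzyl bonds are cut first, then O1–C8a of ring C, then C3–C4 (aldol, then oxidation), and last C2–C1' (aryl Grignard reagent on a Weinreb amide).
Forward: rings A and B are bought as benzene derivatives, and the C2–C3–C4 chain is laid between them as an α-benzyloxy 1,3-diketone. Ring C is the only ring made and is closed last, by dehydrogenative C–O coupling.
Enabling feature: C4a of ring A carries the C4 carbonyl and is flanked by oxygenated C5 and by C8a–H. C8a–H is therefore the sole ortho C–H, it lies para to O6, and the enol oxygen on C2 is placed to form a six-membered ring with it.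
O7 is para to the same carbonyl, so it is the most acidic hydroxyl of the pyrogallol aldehyde. It takes its own protecting group (MOM), which later frees O7 alone for sulfation.
Stereochemistry: the target has no stereocentre. The centres formed in the aldol step are erased by the oxidation and by aromatisation of ring C.

Key step: step 7

Remark on the chemistry: the two aryl sulfate monoesters are drawn as hydrogen sulfates, as in the target SMILES. At the bench they would be kept as salts: pyridinium is exchanged for sodium on a resin column before the hydrogenolysis, because pyridine slows Pd/C, and the proton form is released on a cold H+ cation-exchange resin at the very end. These counter-ion changes are not counted as steps.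

Step 1
Reactants: 1 2,3,4-trihydroxybenzaldehyde
Product: 2 2,3-dihydroxy-4-(methoxymethoxy)benzaldehyde
Conditions: MOMCl (1.05 equiv), K2CO3 (1.05 equiv), acetone, 0 °C to rt, argon
Reagents that add atoms: chloromethyl methyl ether (MOMCl), COCCl
Why: Williamson-type O-alkylation with one equivalent of weak base should occur at the 4-OH, which is para to the formyl group and so the most acidic (a vinylogous carboxylic acid), whereas the 2-OH is hydrogen-bonded to the carbonyl and the 3-OH anion gains no conjugative stabilisation.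

Step 2
Reactants: 2 2,3-dihydroxy-4-(methoxymethoxy)benzaldehyde
Product: 3 2,3-bis(benzyloxy)-4-(methoxymethoxy)benzaldehyde
Conditions: BnBr (2.5 equiv), K2CO3 (3 equiv), DMF, 60 °C
Reagents that add atoms: benzyl bromide, BrCc1ccccc1
Why: Williamson etherification with excess base and halide at 60 °C also alkylates the hydrogen-bonded 2-OH, and K2CO3 touches neither the MOM acetal nor the non-enolisable aldehyde.

Step 3
Reactants: 4 benzyloxyacetyl chloride
Product: 5 2-(benzyloxy)-N-methoxy-N-methylacetamide
Conditions: MeNH(OMe)·HCl, K2CO3, CH2Cl2/H2O, 0 °C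
Reagents that add atoms: N,O-dimethylhydroxylamine hydrochloride, CNOC.Cl
Why: Schotten–Baumann acylation of the amine nitrogen by the acid chloride is fast at 0 °C and gives the Weinreb amide without affecting the benzyl ether.

Step 4
Reactants: 6 1-(benzyloxy)-4-bromobenzene; 5 2-(benzyloxy)-N-methoxy-N-methylacetamide
Product: 8 2-(benzyloxy)-1-[4-(benzyloxy)phenyl]ethan-1-one, via arylmagnesium bromide 7 (not isolated)
Conditions: Mg turnings, THF, 40 °C; then 5, THF, 0 °C; aqueous quench
Reagents that add atoms: none
Why: In this Weinreb ketone synthesis magnesium stays chelated between the N-methoxy oxygen and the former carbonyl oxygen until the quench, so the aryl Grignard reagent adds only once and the α-benzyloxy ketone appears only on work-up.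

Step 5
Reactants: 8 2-(benzyloxy)-1-[4-(benzyloxy)phenyl]ethan-1-one; 3 2,3-bis(benzyloxy)-4-(methoxymethoxy)benzaldehyde
Product: 10 2-(benzyloxy)-3-[2,3-bis(benzyloxy)-4-(methoxymethoxy)phenyl]-1-[4-(benzyloxy)phenyl]-3-hydroxypropan-1-one (racemic mixture of syn/anti diastereomers), via lithium enolate 9 (not isolated)
Conditions: LiN(SiMe3)2 (1.1 equiv), THF, −78 °C; then 3, −78 °C; AcOH quench at −78 °C
Reagents that add atoms: none
Why: Aldol addition of the chelated lithium Z-enolate to a non-enolisable aromatic aldehyde forms C3–C4, and the two new stereocentres arise as a racemic syn/anti mixture that needs no control because both carbons become sp2 in steps 6 and 7.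

Step 6
Reactants: 10 2-(benzyloxy)-3-[2,3-bis(benzyloxy)-4-(methoxymethoxy)phenyl]-1-[4-(benzyloxy)phenyl]-3-hydroxypropan-1-one
Product: 11 2-(benzyloxy)-1-[2,3-bis(benzyloxy)-4-(methoxymethoxy)phenyl]-3-[4-(benzyloxy)phenyl]propane-1,3-dione (racemic, enolisable centre)
Conditions: IBX (2 equiv), EtOAc, 75 °C
Reagents that add atoms: none
Why: IBX oxidation of a β-hydroxy ketone is an established route to 1,3-diketones that stops at this oxidation level and spares benzyl ethers and the MOM acetal, and the one remaining centre is racemic and enolisable.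

Step 7
Reactants: 11 2-(benzyloxy)-1-[2,3-bis(benzyloxy)-4-(methoxymethoxy)phenyl]-3-[4-(benzyloxy)phenyl]propane-1,3-dione
Product: 12 3,5,6-tris(benzyloxy)-2-[4-(benzyloxy)phenyl]-7-(methoxymethoxy)-4H-chromen-4-one
Conditions: Pd(OAc)2 (10 mol %), N-acetylglycine (20 mol %), PhI(OAc)2 (1.5 equiv, in portions), KOAc (2 equiv), t-BuOH/ClCH2CH2Cl, 80 °C
Reagents that add atoms: none
Why: Proposed new method: the C4 carbonyl oxygen, turned toward C8a–H by dipole repulsion from O5 and made the more basic of the two carbonyls by O5 and O7, should bind Pd(OAc)2 and deliver it to the only ortho C–H of ring A, where acetate- or N-acetylglycinate-assisted concerted metalation–deprotonation gives a five-membered C,O-palladacycle of divalent palladium. In a chromone the C4 oxygen lies on the C5 side, so this weak neutral ligand must then dissociate and the C4a–C4 bond turn by half a rotation, which lets the anionic C2 enolate oxygen chelate instead and gives a seven-membered oxapalladacycle. PhI(OAc)2 oxidises it to tetravalent palladium and C(sp2)–O reductive elimination joins O1 to C8a, so the six-membered ring C closes by contraction of that metallacycle (an intramolecular O-arylation of the enol) and is at once an aromatic 4-pyranone; no stereocentre is made and the racemic centre of 11 disappears. The closest known reactions are the ketone-directed ortho acetoxylation and hydroxylation of aryl ketones and the Pd(OAc)2/PhI(OAc)2 C–H lactonisation of biaryl-2-carboxylic acids, which closes a six-membered C–O ring through a palladacycle of the same size; a 1,3-diketone enol is a vinylogous carboxylic acid but has not been shown in this role. The step needs ring A to be metalated ahead of C2'–H and C6'–H of ring B, which the C2 oxygen could direct: C8a–H is para to O6 on a trialkoxy ring and so the better partner for electrophilic palladium, the ring B positions are meta to their only donor, and on ring A itself C5 is blocked and C8 is out of reach of either oxygen. KOAc buffers the medium for the MOM acetal, portionwise oxidant limits acetoxylation at C3, and transfer of acetate rather than the enol oxygen to C8a would not be a loss, because that ester converges on 12 by acyl cleavage and cyclodehydration.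

Step 8
Reactants: 12 3,5,6-tris(benzyloxy)-2-[4-(benzyloxy)phenyl]-7-(methoxymethoxy)-4H-chromen-4-one
Product: 13 3,5,6-tris(benzyloxy)-2-[4-(benzyloxy)phenyl]-7-hydroxy-4H-chromen-4-one
Conditions: 3 M aq. HCl (catalytic), THF, 50 °C
Reagents that add atoms: none
Why: Acid-catalysed hydrolysis of the phenolic MOM acetal in dilute acid at 50 °C is much faster than cleavage of aryl benzyl ethers, including the one on O5 peri to the carbonyl.

Step 9
Reactants: 13 3,5,6-tris(benzyloxy)-2-[4-(benzyloxy)phenyl]-7-hydroxy-4H-chromen-4-one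
Product: 14 3,5,6-tris(benzyloxy)-2-[4-(benzyloxy)phenyl]-4-oxo-4H-chromen-7-yl hydrogen sulfate
Conditions: SO3·pyridine (4 equiv), DMF, 25 °C
Reagents that add atoms: sulfur trioxide–pyridine complex, O=S(=O)([O-])[n+]1ccccc1
Why: This is O-sulfation of a phenol with a sulfur trioxide–amine complex, and the 7-OH is the only free hydroxyl, so no site selectivity is needed.

Step 10
Reactants: 14 3,5,6-tris(benzyloxy)-2-[4-(benzyloxy)phenyl]-4-oxo-4H-chromen-7-yl hydrogen sulfate
Product: 15 3,5,6-trihydroxy-2-(4-hydroxyphenyl)-4-oxo-4H-chromen-7-yl hydrogen sulfate (6-hydroxykaempferol 7-O-sulfate, CNP0164757.0)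
Conditions: H2 (1 atm), 10% Pd/C, MeOH/THF, 25 °C, work-up under argon
Reagents that add atoms: none
Why: Catalytic hydrogenolysis cleaves the four benzyl–oxygen bonds, while an aryl sulfate salt and the C2=C3 bond of a flavonol, which is part of an aromatic pyranone, are known to survive Pd/C under one atmosphere of hydrogen.

Compound list
1 | 2,3,4-trihydroxybenzaldehyde | O=Cc1ccc(O)c(O)c1O | starting material
2 | 2,3-dihydroxy-4-(methoxymethoxy)benzaldehyde | O=Cc1ccc(OCOC)c(O)c1O | intermediate
3 | 2,3-bis(benzyloxy)-4-(methoxymethoxy)benzaldehyde | O=Cc1ccc(OCOC)c(OCc2ccccc2)c1OCc1ccccc1 | intermediate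
4 | benzyloxyacetyl chloride | O=C(Cl)COCc1ccccc1 | starting material
5 | 2-(benzyloxy)-N-methoxy-N-methylacetamide | CON(C)C(=O)COCc1ccccc1 | intermediate
6 | 1-(benzyloxy)-4-bromobenzene | Brc1ccc(OCc2ccccc2)cc1 | starting material
7 | [4-(benzyloxy)phenyl]magnesium bromide (not isolated) | Br[Mg]c1ccc(OCc2ccccc2)cc1 | intermediate
8 | 2-(benzyloxy)-1-[4-(benzyloxy)phenyl]ethan-1-one | O=C(COCc1ccccc1)c1ccc(OCc2ccccc2)cc1 | intermediate
9 | lithium (Z)-2-(benzyloxy)-1-[4-(benzyloxy)phenyl]ethen-1-olate (not isolated) | [Li]O/C(=C\OCc1ccccc1)c1ccc(OCc2ccccc2)cc1 | intermediate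
10 | 2-(benzyloxy)-3-[2,3-bis(benzyloxy)-4-(methoxymethoxy)phenyl]-1-[4-(benzyloxy)phenyl]-3-hydroxypropan-1-one (racemic syn/anti mixture, configuration left open) | O=C(c1ccc(OCc2ccccc2)cc1)C(OCc1ccccc1)C(O)c1ccc(OCOC)c(OCc2ccccc2)c1OCc1ccccc1 | intermediate
11 | 2-(benzyloxy)-1-[2,3-bis(benzyloxy)-4-(methoxymethoxy)phenyl]-3-[4-(benzyloxy)phenyl]propane-1,3-dione (racemic, enolisable) | O=C(c1ccc(OCOC)c(OCc2ccccc2)c1OCc1ccccc1)C(OCc1ccccc1)C(=O)c1ccc(OCc2ccccc2)cc1 | intermediate
12 | 3,5,6-tris(benzyloxy)-2-[4-(benzyloxy)phenyl]-7-(methoxymethoxy)-4H-chromen-4-one | O=c1c(OCc2ccccc2)c(-c2ccc(OCc3ccccc3)cc2)oc2cc(OCOC)c(OCc3ccccc3)c(OCc3ccccc3)c12 | intermediate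
13 | 3,5,6-tris(benzyloxy)-2-[4-(benzyloxy)phenyl]-7-hydroxy-4H-chromen-4-one | O=c1c(OCc2ccccc2)c(-c2ccc(OCc3ccccc3)cc2)oc2cc(O)c(OCc3ccccc3)c(OCc3ccccc3)c12 | intermediate
14 | 3,5,6-tris(benzyloxy)-2-[4-(benzyloxy)phenyl]-4-oxo-4H-chromen-7-yl hydrogen sulfate | O=c1c(OCc2ccccc2)c(-c2ccc(OCc3ccccc3)cc2)oc2cc(OS(=O)(=O)O)c(OCc3ccccc3)c(OCc3ccccc3)c12 | intermediate
15 | 3,5,6-trihydroxy-2-(4-hydroxyphenyl)-4-oxo-4H-chromen-7-yl hydrogen sulfate | O=c1c(O)c(-c2ccc(O)cc2)oc2cc(OS(=O)(=O)O)c(O)c(O)c12 | target

Total step count: 10. Longest linear sequence: 8 steps (1, 2, 5–10; the branch 3, 4, 5–10 is equally long).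

Steps most likely to fail

Step 7. Three processes may defeat the closure:
- divalent palladium is sequestered as an O,O-chelated diketonate;
- ring B is metalated at C2'/C6' under direction of the C2 oxygen;
- PhI(OAc)2 acetoxylates the enolisable C3 directly.

The fallback uses known chemistry only and places the oxygen that becomes O1 on ring A before the chain is built. It sets out from aldehyde 3. Condensation with t-BuNH2 and imine-directed iridium-catalysed ortho C–H borylation ([Ir(OMe)(cod)]2, 8-aminoquinoline, B2pin2, THF, 80 °C, imine hydrolysed on work-up) should give 2,3-bis(benzyloxy)-4-(methoxymethoxy)-6-(4,4,5,5-tetramethyl-1,3,2-dioxaborolan-2-yl)benzaldehyde F1. Oxidation with NaBO3·4H2O in THF/H2O should give 2,3-bis(benzyloxy)-6-hydroxy-4-(methoxymethoxy)benzaldehyde F2. MOMCl with K2CO3 in DMF should give 2,3-bis(benzyloxy)-4,6-bis(methoxymethoxy)benzaldehyde F3. Aldol addition of enolate 9 should give 2-(benzyloxy)-3-[2,3-bis(benzyloxy)-4,6-bis(methoxymethoxy)phenyl]-1-[4-(benzyloxy)phenyl]-3-hydroxypropan-1-one F4. IBX in EtOAc should give 2-(benzyloxy)-1-[2,3-bis(benzyloxy)-4,6-bis(methoxymethoxy)phenyl]-3-[4-(benzyloxy)phenyl]propane-1,3-dione F5. Aqueous HCl in THF at 50 °C then removes both MOM groups, and the freed 2-hydroxyaryl 1,3-diketone cyclodehydrates as in the last stage of a Baker–Venkataraman flavone synthesis. The route is rejoined at 13.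

Step 10. The O7–S bond may solvolyse under acid as the phenols are unmasked, the hydrogenolysis may stall through catalyst poisoning, and the freed 5,6-dihydroxy unit may oxidise in air. In the fallback the sulfate travels as a neutral diester until the last operation. From 13, 2,2,2-trichloroethyl chlorosulfate (Et3N, DMAP, THF, 0 °C) should give 3,5,6-tris(benzyloxy)-2-[4-(benzyloxy)phenyl]-4-oxo-4H-chromen-7-yl 2,2,2-trichloroethyl sulfate F6, which can be purified on silica. Pd/C with HCO2NH4 in MeOH then removes the four benzyl groups by transfer hydrogenolysis and the trichloroethyl group by reductive fragmentation. The medium is buffered, and the sequence arrives at 15 as its ammonium salt, converted to the proton form as in the remark.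

Step 1. Alkylation may spread to O3 or go twice, and the pyrogallol may oxidise in air under base. The fallback removes O2 from the competition with a temporary bridge. From 1, heating with Ph2CCl2 in Ph2O at 170 °C ties O3 to O4 and leaves the hydrogen-bonded 2-OH free, to give 4-hydroxy-2,2-diphenyl-1,3-benzodioxole-5-carbaldehyde F7. BnBr with K2CO3 should give 4-(benzyloxy)-2,2-diphenyl-1,3-benzodioxole-5-carbaldehyde F8. Aqueous AcOH at reflux should release 2-(benzyloxy)-3,4-dihydroxybenzaldehyde F9. Only two hydroxyls now compete, which is the well-studied case of a 3,4-dihydroxybenzaldehyde, where monoalkylation para to the formyl group is routine. MOMCl with one equivalent of i-Pr2NEt should give 2-(benzyloxy)-3-hydroxy-4-(methoxymethoxy)benzaldehyde F10. Benzylation of the last hydroxyl returns to 3.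

Further compounds
F1 | step 7 | 2,3-bis(benzyloxy)-4-(methoxymethoxy)-6-(4,4,5,5-tetramethyl-1,3,2-dioxaborolan-2-yl)benzaldehyde | O=Cc1c(B2OC(C)(C)C(C)(C)O2)cc(OCOC)c(OCc2ccccc2)c1OCc1ccccc1
F2 | step 7 | 2,3-bis(benzyloxy)-6-hydroxy-4-(methoxymethoxy)benzaldehyde | O=Cc1c(O)cc(OCOC)c(OCc2ccccc2)c1OCc1ccccc1
F3 | step 7 | 2,3-bis(benzyloxy)-4,6-bis(methoxymethoxy)benzaldehyde | O=Cc1c(OCOC)cc(OCOC)c(OCc2ccccc2)c1OCc1ccccc1
F4 | step 7 | 2-(benzyloxy)-3-[2,3-bis(benzyloxy)-4,6-bis(methoxymethoxy)phenyl]-1-[4-(benzyloxy)phenyl]-3-hydroxypropan-1-one (diastereomer mixture) | O=C(c1ccc(OCc2ccccc2)cc1)C(OCc1ccccc1)C(O)c1c(OCOC)cc(OCOC)c(OCc2ccccc2)c1OCc1ccccc1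
F5 | step 7 | 2-(benzyloxy)-1-[2,3-bis(benzyloxy)-4,6-bis(methoxymethoxy)phenyl]-3-[4-(benzyloxy)phenyl]propane-1,3-dione | O=C(c1ccc(OCc2ccccc2)cc1)C(OCc1ccccc1)C(=O)c1c(OCOC)cc(OCOC)c(OCc2ccccc2)c1OCc1ccccc1
F6 | step 10 | 3,5,6-tris(benzyloxy)-2-[4-(benzyloxy)phenyl]-4-oxo-4H-chromen-7-yl 2,2,2-trichloroethyl sulfate | O=c1c(OCc2ccccc2)c(-c2ccc(OCc3ccccc3)cc2)oc2cc(OS(=O)(=O)OCC(Cl)(Cl)Cl)c(OCc3ccccc3)c(OCc3ccccc3)c12
F7 | step 1 | 4-hydroxy-2,2-diphenyl-1,3-benzodioxole-5-carbaldehyde | O=Cc1ccc2OC(c3ccccc3)(c3ccccc3)Oc2c1O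
F8 | step 1 | 4-(benzyloxy)-2,2-diphenyl-1,3-benzodioxole-5-carbaldehyde | O=Cc1ccc2OC(c3ccccc3)(c3ccccc3)Oc2c1OCc1ccccc1
F9 | step 1 | 2-(benzyloxy)-3,4-dihydroxybenzaldehyde | O=Cc1ccc(O)c(O)c1OCc1ccccc1
F10 | step 1 | 2-(benzyloxy)-3-hydroxy-4-(methoxymethoxy)benzaldehyde | O=Cc1ccc(OCOC)c(O)c1OCc1ccccc1
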